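## Structural features

The target is a furofuran lignan: two tetrahydrofuran rings cis-fused along C3a–C6a (a 3,7-dioxabicyclo[3.3.0]octane). The numbering used throughout is C1 (bearing ring A, 4-hydroxy-3-methoxyphenyl), O2, C3, C3a, C4 (bearing ring B, 3-hydroxy-4,5-dimethoxyphenyl), O5, C6 and C6a. Four contiguous stereocentres run C1–C6a–C3a–C4 with the configuration (1S,3aR,4S,6aR): the bridgehead hydrogens are cis and both aryl groups lie on the convex (exo) face. The core is C2-symmetric in shape but the two aryl groups differ, so a dimerisation is excluded and each aryl group, with its one free phenol, has to be introduced separately and masked. C1–O2 and C4–O5 are benzylic ether bonds para to oxygen donors: acid ionises them and equilibrates exo and endo aryl isomers of similar energy, and hydrogenolysis can cut them, so late steps have to be basic or neutral. The real difficulty is the absolute configuration of the bridgehead pair together with the relative configuration of two benzylic centres that carry no directing group in the product. The key step uses the make-up of ring C1–O2–C3–C3a–C6a: C1 is a benzylic carbon bonded to O2 (the β-carbon of an arylidene acceptor after uptake of an alkoxide), and C3a–C6a joins a potential malonate carbanion to a potential allyl terminus whose leftover vinyl group masks the C4 aryl ketone.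

## Logic of the disconnections

18 to 17: the two aryl O–benzyl bonds are cut. The phenols must stay masked through ylide, hydride, alkoxide and palladium chemistry, and benzyl ethers are inert to all of these. The demand on the forward step is that hydrogenolysis removes the aryl benzyl ethers without cutting C1–O2 or C4–O5.

17 to 15 (through 16): the O5–C6 bond is cut, not C4–O5. The C4–O bond then arrives intact from a carbinol, so C4 is never a cation, and C6 is a primary carbon where displacement is easy. The second ring is reduced to a 1,4-diol. The forward step must activate the primary hydroxyl selectively and close under base.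

15 to 14: C6 is raised to the carboxyl level, making the diol the reduction product of a cis-fused lactone. The lactone holds C6a and ties the C4 oxygen in place. The forward step only needs a hydride that breaks no bond to a stereocentre.

14 to 13: a methoxycarbonyl group is added at C6a, which turns C6a into a malonate carbon. The forward step has to remove only the ester that is not part of the lactone, and protonation at C6a must give the cis ring fusion, which the bicycle enforces.

13 to 11 (through 12): the lactone acyl–O5 bond and the C4–H bond are cut, so C4 becomes a ketone carbon and the two esters on C6a become equivalent. The forward step must deliver hydride to the ketone face that gives 4S, under control from C3a, and only the ester cis to the new carbinol can lactonise.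

11 to 10: the C4 ketone is replaced by a C4 methylene (a 1-arylvinyl group). A ketone with an acidic C3a–H and a β-alkoxy group could not pass through the annulation, whereas the vinyl group is exactly what an allylpalladium unit leaves behind. The forward step is an alkene cleavage that spares two electron-rich arenes.

10 to 3 and 9: C1–O2 and C3a–C6a are cut. This opens ring C1–O2–C3–C3a–C6a into two pieces of similar size, one achiral and one racemic, and removes two stereocentres. The forward step must set C3a by the catalyst, place the C1 aryl trans to the C3a alkenyl group, and attack the substituted allyl terminus.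

3 to 1 and 2: the C1=C6a double bond is cut (carbonyl condensation). Both esters are the same, so no alkene geometry arises.

9 to 8: the epoxide C–C bond to its methylene carbon is cut, leaving an enal carbonyl. The forward methylene transfer must add to the carbonyl, not to the conjugated alkene.

8 to 6 (through 7) and 6 to 5: the α-methylene C=C bond and then the homologating C=C bond are cut, back to an aryl aldehyde. The forward sequence must keep the self-condensing aldehyde 7 from being stored.

5 to 4: the O–benzyl bond on ring B is cut, back to the purchased phenol.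

## Other disconnections considered

Alternative 1: The cut is at C4–C3a and C1–C6a, with C3 and C6 carried as the acetal and carbonyl carbons of the menthyloxybutenolide A1. In the forward step the lithiated dithiane A2 adds to A1 anti to the menthyloxy group, and the lactone enolate is trapped by aldehyde 1 anti to the new dithianyl group, giving A3.
- In its favour: three components are joined in one operation, both bridgehead centres come from a cheap stoichiometric auxiliary, and no chiral catalyst has to be found.
- Against it here: neither target ring is closed. The aldol carbinol (C1) usually forms with modest selectivity. The dithiane has to be removed next to electron-rich arenes, C4 is created later by a ketone reduction, and C3 must be brought down from the acetal level. Both rings are then closed from a tetraol in which two 1,4-diol pairings compete and in which the benzylic centres are exposed to ionisation.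
- Comparison on structure: A3 holds all skeletal carbons and both bridgehead centres, while 10 holds one ring, C1 and C3a.
- Comparison on mechanism: auxiliary control of the bridgeheads is better established than ligand control of a zwitterionic annulation, and on this point alternative 1 is the better. The chosen plan sets each benzylic centre in a defined event and closes the second ring without touching either.
- Comparison on step economy: alternative 1 should need about nine or ten steps against twelve, and is the better on this count.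

Alternative 2: The cut is inside ring B, at the bond between the hydroxyl-bearing carbon and the neighbouring CH, so ring B is made last. In the forward step, heating the alkenylcyclobutenone A4 opens the four-membered ring to a dienylketene, which closes by a 6π process and tautomerises to the phenol A5.
- In its favour: the ring B hydroxyl is formed free and in a defined position next to the two methoxy groups, the conditions are neutral and thermal, and one protecting group is saved. On protecting-group economy it is the better plan. As a single step the pericyclic cascade is at least the equal of the palladium annulation in reliability.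
- Against it here: the ring B pattern can be bought as 4, so the step solves a problem that does not exist. A4 needs the whole stereodefined furofuran first, with a C4 substituent that is not an aryl group, followed by several steps of squaric ester chemistry.
- Comparison on structure and step economy: it leaves the four stereocentres unaddressed and is clearly longer and more linear than the chosen plan.

Alternative 3: The cut is at C6–C6a, C3–C3a, O5–C6 and O2–C3. In the forward step the ene-diol A6, with PdCl2, CuCl2 as reoxidant and CO, forms an alkoxycarbonylpalladium species that adds syn across the alkene; a second CO insertion and lactonisation give the bis-lactone A7.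
- In its favour: two rings, four bonds and both bridgehead centres are formed in one step from an acyclic precursor whose carbinol centres already fix C1 and C4. On bond-forming efficiency it is the better plan, and on paper it is also shorter (about nine or ten steps).
- Against it here: A6 is a bis-benzylic, bis-allylic diol with electron-rich aryl groups. Under oxidising divalent palladium with copper salts it can ionise, transpose or oxidise to an enone. The alkene face must be chosen relative to both carbinols to give exo aryl groups. Both lactone carbonyls then have to be reduced to CH2, which reopens both rings through a tetraol. The unsymmetrical diol also needs two separate asymmetric carbinol constructions.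
- Comparison on structure and mechanism: the chosen plan uses one catalytic asymmetric event and never reopens a ring once it is closed; alternative 3 is more elegant in its two-directional use of the near-symmetry.

Key step: step 6

Remark: 1 is bought as the benzyl ether (one O-benzylation away from vanillin). The ligand in step 6 is written as (R,R); this stands for whichever enantiomer gives (4R) in 10, and the mirror-image ligand is to be used if the sense of induction proves opposite.

## Route

Step 1
Reactants: 1 4-(benzyloxy)-3-methoxybenzaldehyde; 2 dimethyl malonate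
Product: 3 dimethyl 2-[4-(benzyloxy)-3-methoxybenzylidene]malonate
Conditions: piperidine (10 mol%), AcOH (10 mol%), PhMe, reflux, Dean–Stark
Reagents that add atoms: none
Why: Knoevenagel condensation driven by azeotropic removal of water; the two esters are identical, so the alkene has no geometry to control.

Step 2
Reactants: 4 3-hydroxy-4,5-dimethoxybenzaldehyde
Product: 5 3-(benzyloxy)-4,5-dimethoxybenzaldehyde
Conditions: BnBr, K2CO3, DMF, 60 °C
Reagents that add atoms: benzyl bromide, BrCc1ccccc1
Why: Williamson etherification of the only phenol; the benzyl ether is inert to every later step up to the last one.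

Step 3
Reactants: 5 3-(benzyloxy)-4,5-dimethoxybenzaldehyde
Product: 6 1-(benzyloxy)-2,3-dimethoxy-5-(2-methoxyethenyl)benzene (E/Z mixture)
Conditions: Ph3P(CH2OMe)Cl, KOt-Bu, THF, 0 °C to rt
Reagents that add atoms: (methoxymethyl)triphenylphosphonium chloride, COC[P+](c1ccccc1)(c1ccccc1)c1ccccc1.[Cl-]
Why: Wittig one-carbon homologation to an enol ether; the alkene geometry is irrelevant because both isomers hydrolyse to the same aldehyde.

Step 4
Reactants: 6 1-(benzyloxy)-2,3-dimethoxy-5-(2-methoxyethenyl)benzene
Product: 8 2-[3-(benzyloxy)-4,5-dimethoxyphenyl]prop-2-enal, via arylacetaldehyde 7 (not isolated)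
Conditions: 88% aq. HCO2H, CH2Cl2, rt; concentrate; then 37% aq. CH2O, pyrrolidine (10 mol%), EtCO2H (10 mol%), i-PrOH, 45 °C
Reagents that add atoms: water, O; formaldehyde, C=O
Why: Acid hydrolysis of the enol ether gives 7, which undergoes amine-catalysed Mannich condensation with formaldehyde and elimination (α-methylenation) at its only α-position; keeping 7 in the flask avoids storing an aldol-prone arylacetaldehyde.

Step 5
Reactants: 8 2-[3-(benzyloxy)-4,5-dimethoxyphenyl]prop-2-enal
Product: 9 rac-2-{1-[3-(benzyloxy)-4,5-dimethoxyphenyl]ethenyl}oxirane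
Conditions: Me3S+ I−, n-BuLi, THF, −10 °C; then 8, −10 °C to rt
Reagents that add atoms: trimethylsulfonium iodide, C[S+](C)C.[I-]
Why: Corey–Chaykovsky epoxidation; the unstabilised sulfonium ylide adds to the carbonyl and not to the conjugated alkene, and the racemic epoxide is sufficient because step 6 is stereoconvergent.

Step 6
Reactants: 3 dimethyl 2-[4-(benzyloxy)-3-methoxybenzylidene]malonate; 9 rac-2-{1-[3-(benzyloxy)-4,5-dimethoxyphenyl]ethenyl}oxirane
Product: 10 dimethyl (2R,4R)-2-[4-(benzyloxy)-3-methoxyphenyl]-4-{1-[3-(benzyloxy)-4,5-dimethoxyphenyl]ethenyl}oxolane-3,3-dicarboxylate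
Conditions: Pd2(dba)3·CHCl3 (2.5 mol%), (R,R)-N,N'-(cyclohexane-1,2-diyl)bis[2-(diphenylphosphanyl)benzamide] (7.5 mol%), 3 (1.0 equiv), 9 (1.3 equiv), THF, rt to 40 °C
Reagents that add atoms: none
Why: Zerovalent palladium ionises 9 to a zwitterionic π-allylpalladium alkoxide; the alkoxide O2 adds reversibly to the benzylic carbon of 3 (oxa-Michael, C1–O2) and the malonate carbanion C6a then attacks the allyl terminus C3a on the face opposite palladium (C3a–C6a). The closest known reaction type is the palladium-catalysed zwitterionic (3+2) cycloaddition of vinyl epoxides with doubly activated alkenes, joined to the dynamic kinetic asymmetric allylic alkylation of vinyl epoxides under a chiral diphosphine. Ring C1–O2–C3–C3a–C6a closes in a 5-exo mode at the substituted allyl terminus, whereas attack at the CH2 terminus would need a seven-membered ring and should not compete. C3a is set by the ligand: the two diastereomeric π-allyl complexes interconvert by π–σ–π exchange through the unsubstituted CH2 terminus faster than the bimolecular capture of 3, so racemic 9 converges on one series. C1 is set relative to C3a in the ring-closing transition state, where the ring A aryl group and the bulky palladium-bound allyl unit take opposite faces of the forming ring, and because the oxa-Michael step is reversible the C1-epimeric zwitterions equilibrate and the trans pathway should be drained. The step also needs cycloaddition to outrun isomerisation of the zwitterion to a dienol, which the doubly activated acceptor and the slight excess of 9 are expected to secure.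

Step 7
Reactants: 10 dimethyl (2R,4R)-2-[4-(benzyloxy)-3-methoxyphenyl]-4-{1-[3-(benzyloxy)-4,5-dimethoxyphenyl]ethenyl}oxolane-3,3-dicarboxylate
Product: 11 dimethyl (2R,4R)-2-[4-(benzyloxy)-3-methoxyphenyl]-4-[3-(benzyloxy)-4,5-dimethoxybenzoyl]oxolane-3,3-dicarboxylate
Conditions: OsO4 (2 mol%), NaIO4 (4 equiv), 2,6-lutidine, dioxane–H2O (3:1), rt
Reagents that add atoms: osmium tetroxide, O=[Os](=O)(=O)=O; sodium periodate, [Na+].[O-]I(=O)(=O)=O
Why: Lemieux–Johnson cleavage of the only alkene, chosen over ozone because of the two electron-rich arenes; 2,6-lutidine keeps the medium near neutral so that the newly acidic C3a–H is not epimerised and O2 is not β-eliminated.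

Step 8
Reactants: 11 dimethyl (2R,4R)-2-[4-(benzyloxy)-3-methoxyphenyl]-4-[3-(benzyloxy)-4,5-dimethoxybenzoyl]oxolane-3,3-dicarboxylate
Product: 13 methyl (1R,3aR,4S,6aS)-1-[4-(benzyloxy)-3-methoxyphenyl]-4-[3-(benzyloxy)-4,5-dimethoxyphenyl]-6-oxotetrahydro-1H,3H-furo[3,4-c]furan-6a(6H)-carboxylate, via hydroxy diester 12 (not isolated)
Conditions: NaBH4, CeCl3·7H2O, MeOH–THF, −40 to 0 °C; AcOH, concentrate; then PPTS (cat.), PhMe, 50 °C
Reagents that add atoms: none
Why: Luche-type ketone reduction followed by lactonisation; C4 is set by substrate control, hydride adding anti to the quaternary C6a with the carbonyl oxygen on the side of C3 (Felkin–Anh model, also the sense expected for a chelate through O2), which should give the (S)-carbinol. Only the ester cis to the carbinol side chain can close a cis-fused γ-lactone, which fixes O5–C6 and marks the other ester for removal.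

Step 9
Reactants: 13 methyl (1R,3aR,4S,6aS)-1-[4-(benzyloxy)-3-methoxyphenyl]-4-[3-(benzyloxy)-4,5-dimethoxyphenyl]-6-oxotetrahydro-1H,3H-furo[3,4-c]furan-6a(6H)-carboxylate
Product: 14 (1S,3aR,4S,6aS)-1-[4-(benzyloxy)-3-methoxyphenyl]-4-[3-(benzyloxy)-4,5-dimethoxyphenyl]tetrahydro-1H,3H-furo[3,4-c]furan-6-one
Conditions: LiCl, H2O (2 equiv), DMSO, 140 °C
Reagents that add atoms: none
Why: Krapcho dealkoxycarbonylation: chloride demethylates the ester, carbon dioxide is lost and the lactone enolate is protonated; C6a can only take up the proton to give the cis-fused bicycle, so H6a ends cis to H3a.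

Step 10
Reactants: 14 (1S,3aR,4S,6aS)-1-[4-(benzyloxy)-3-methoxyphenyl]-4-[3-(benzyloxy)-4,5-dimethoxyphenyl]tetrahydro-1H,3H-furo[3,4-c]furan-6-one
Product: 15 (S)-[3-(benzyloxy)-4,5-dimethoxyphenyl]{(3R,4R,5S)-5-[4-(benzyloxy)-3-methoxyphenyl]-4-(hydroxymethyl)oxolan-3-yl}methanol
Conditions: LiAlH4, THF, 0 °C; H2O, 15% aq. NaOH
Reagents that add atoms: none
Why: Hydride reduction of the lactone to the 1,4-diol; no bond to a stereocentre is broken, so all four centres are carried over unchanged.

Step 11
Reactants: 15 (S)-[3-(benzyloxy)-4,5-dimethoxyphenyl]{(3R,4R,5S)-5-[4-(benzyloxy)-3-methoxyphenyl]-4-(hydroxymethyl)oxolan-3-yl}methanol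
Product: 17 (1S,3aR,4S,6aR)-1-[4-(benzyloxy)-3-methoxyphenyl]-4-[3-(benzyloxy)-4,5-dimethoxyphenyl]tetrahydro-1H,3H-furo[3,4-c]furan, via primary tosylate 16 (not isolated)
Conditions: TsCl (1.1 equiv), pyridine, CH2Cl2, 0 °C; concentrate; then KOt-Bu, THF, 0 °C to rt
Reagents that add atoms: none
Why: Selective sulfonylation of the primary hydroxyl followed by intramolecular Williamson etherification (5-exo-tet) by the C4 alkoxide; the C4–O bond is never broken, so C4 is retained, and the basic medium prevents ionisation at either benzylic carbon.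

Step 12
Reactants: 17 (1S,3aR,4S,6aR)-1-[4-(benzyloxy)-3-methoxyphenyl]-4-[3-(benzyloxy)-4,5-dimethoxyphenyl]tetrahydro-1H,3H-furo[3,4-c]furan
Product: 18 4-[(1S,3aR,4S,6aR)-4-(3-hydroxy-4,5-dimethoxyphenyl)tetrahydro-1H,3H-furo[3,4-c]furan-1-yl]-2-methoxyphenol (CNP0324902.1)
Conditions: H2 (1 atm), 10% Pd/C, EtOAc, rt, stopped at full conversion
Reagents that add atoms: none
Why: Hydrogenolysis of the two aryl benzyl ethers, which are cleaved faster than dialkyl benzylic ethers; the aprotic neutral solvent and short contact time are meant to spare C1–O2 and C4–O5.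

## Compound list

1 | 4-(benzyloxy)-3-methoxybenzaldehyde | COc1cc(C=O)ccc1OCc1ccccc1 | starting material
2 | dimethyl malonate | COC(=O)CC(=O)OC | starting material
3 | dimethyl 2-[4-(benzyloxy)-3-methoxybenzylidene]malonate | COC(=O)C(=Cc1ccc(OCc2ccccc2)c(OC)c1)C(=O)OC | intermediate
4 | 3-hydroxy-4,5-dimethoxybenzaldehyde | COc1cc(C=O)cc(O)c1OC | starting material
5 | 3-(benzyloxy)-4,5-dimethoxybenzaldehyde | COc1cc(C=O)cc(OCc2ccccc2)c1OC | intermediate
6 | 1-(benzyloxy)-2,3-dimethoxy-5-(2-methoxyethenyl)benzene (E/Z mixture) | COC=Cc1cc(OCc2ccccc2)c(OC)c(OC)c1 | intermediate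
7 | 2-[3-(benzyloxy)-4,5-dimethoxyphenyl]acetaldehyde | O=CCc1cc(OCc2ccccc2)c(OC)c(OC)c1 | intermediate
8 | 2-[3-(benzyloxy)-4,5-dimethoxyphenyl]prop-2-enal | C=C(C=O)c1cc(OCc2ccccc2)c(OC)c(OC)c1 | intermediate
9 | rac-2-{1-[3-(benzyloxy)-4,5-dimethoxyphenyl]ethenyl}oxirane | C=C(C1CO1)c1cc(OCc2ccccc2)c(OC)c(OC)c1 | intermediate
10 | dimethyl (2R,4R)-2-[4-(benzyloxy)-3-methoxyphenyl]-4-{1-[3-(benzyloxy)-4,5-dimethoxyphenyl]ethenyl}oxolane-3,3-dicarboxylate | COc1cc([C@H]2OC[C@H](C(=C)c3cc(OCc4ccccc4)c(OC)c(OC)c3)C2(C(=O)OC)C(=O)OC)ccc1OCc1ccccc1 | intermediate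
11 | dimethyl (2R,4R)-2-[4-(benzyloxy)-3-methoxyphenyl]-4-[3-(benzyloxy)-4,5-dimethoxybenzoyl]oxolane-3,3-dicarboxylate | COc1cc([C@H]2OC[C@H](C(=O)c3cc(OCc4ccccc4)c(OC)c(OC)c3)C2(C(=O)OC)C(=O)OC)ccc1OCc1ccccc1 | intermediate
12 | dimethyl (2R,4R)-2-[4-(benzyloxy)-3-methoxyphenyl]-4-{(S)-[3-(benzyloxy)-4,5-dimethoxyphenyl](hydroxy)methyl}oxolane-3,3-dicarboxylate | COc1cc([C@H]2OC[C@H]([C@H](O)c3cc(OCc4ccccc4)c(OC)c(OC)c3)C2(C(=O)OC)C(=O)OC)ccc1OCc1ccccc1 | intermediate
13 | methyl (1R,3aR,4S,6aS)-1-[4-(benzyloxy)-3-methoxyphenyl]-4-[3-(benzyloxy)-4,5-dimethoxyphenyl]-6-oxotetrahydro-1H,3H-furo[3,4-c]furan-6a(6H)-carboxylate | COc1cc([C@H]2OC[C@H]3[C@]2(C(=O)OC)C(=O)O[C@@H]3c2cc(OCc4ccccc4)c(OC)c(OC)c2)ccc1OCc1ccccc1 | intermediate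
14 | (1S,3aR,4S,6aS)-1-[4-(benzyloxy)-3-methoxyphenyl]-4-[3-(benzyloxy)-4,5-dimethoxyphenyl]tetrahydro-1H,3H-furo[3,4-c]furan-6-one | COc1cc([C@H]2OC[C@H]3[C@@H]2C(=O)O[C@@H]3c2cc(OCc4ccccc4)c(OC)c(OC)c2)ccc1OCc1ccccc1 | intermediate
15 | (S)-[3-(benzyloxy)-4,5-dimethoxyphenyl]{(3R,4R,5S)-5-[4-(benzyloxy)-3-methoxyphenyl]-4-(hydroxymethyl)oxolan-3-yl}methanol | COc1cc([C@H]2OC[C@H]([C@H](O)c3cc(OCc4ccccc4)c(OC)c(OC)c3)[C@@H]2CO)ccc1OCc1ccccc1 | intermediate
16 | {(2S,3R,4R)-2-[4-(benzyloxy)-3-methoxyphenyl]-4-{(S)-[3-(benzyloxy)-4,5-dimethoxyphenyl](hydroxy)methyl}oxolan-3-yl}methyl 4-methylbenzenesulfonate | COc1cc([C@H]2OC[C@H]([C@H](O)c3cc(OCc4ccccc4)c(OC)c(OC)c3)[C@@H]2COS(=O)(=O)c2ccc(C)cc2)ccc1OCc1ccccc1 | intermediate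
17 | (1S,3aR,4S,6aR)-1-[4-(benzyloxy)-3-methoxyphenyl]-4-[3-(benzyloxy)-4,5-dimethoxyphenyl]tetrahydro-1H,3H-furo[3,4-c]furan | COc1cc([C@H]2OC[C@H]3[C@@H]2CO[C@@H]3c2cc(OCc4ccccc4)c(OC)c(OC)c2)ccc1OCc1ccccc1 | intermediate
18 | 4-[(1S,3aR,4S,6aR)-4-(3-hydroxy-4,5-dimethoxyphenyl)tetrahydro-1H,3H-furo[3,4-c]furan-1-yl]-2-methoxyphenol | COc1cc([C@H]2OC[C@H]3[C@@H]2CO[C@@H]3c2cc(O)c(OC)c(OC)c2)ccc1O | target

## Step count and least certain steps

Total step count: 12 steps. Longest linear sequence: 11 steps (from 4 to 18 through steps 2 to 12).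

Step 6 (key step). The most likely failure is slow capture of the zwitterion by the electron-rich, only moderately electrophilic acceptor 3, so that isomerisation or oligomerisation of the π-allyl alkoxide outruns cycloaddition. Incomplete trans selection at C1 and loss of enantiocontrol are further risks if ring closure becomes faster than π–σ–π equilibration. The fallback sets out from 1 and 9 and comes back at 10. Aldehyde 1 would be condensed with 2,2-dimethyl-1,3-dioxane-4,6-dione to the far more electrophilic 5-[4-(benzyloxy)-3-methoxybenzylidene]-2,2-dimethyl-1,3-dioxane-4,6-dione F1. The same palladium catalyst and 9 should then give the spiro adduct F2, in which the more reversible oxa-Michael step also gives C1 more chance to adjust. NaOMe in MeOH would open the dioxanedione with loss of acetone to the half ester F3, and MeI in DMF would convert the carboxylate into 10.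

Step 4. The risk is self-condensation of 7 and dimerisation (hetero-Diels–Alder) or polymerisation of the 2-arylacrolein 8 while it is formed and concentrated. The fallback sets out from 5 and comes back at 9 without passing through an enal. Vinylmagnesium bromide would give the allylic alcohol F4. Hydroxyl-directed epoxidation (VO(acac)2, t-BuOOH) would give the epoxy alcohol F5, and Dess–Martin oxidation the oxiranyl aryl ketone F6. Wittig methylenation (Ph3PCH3Br, KOt-Bu) would then give 9.

Step 8. The risk is poor facial selectivity in the hydride addition, or base-induced epimerisation at C3a before reduction. The fallback sets out from 11 and comes back at 17, and moves the control of C4 from the reduction to the ring closure. The reduction would be run without regard to selectivity, giving 12 together with its C4 epimer F7 and, after lactonisation, 13 with the epimeric lactone ester F8. Steps 9 and 10 would carry the mixture to 14 with the epimeric lactone F9, and to 15 with the epimeric diol F10. Both diols would then be closed with a catalytic sulfonic acid (CSA, CH2Cl2, 0 °C) through the common C4 benzylic cation. Attack of the hydroxymethyl group should place ring B on the convex face, as in quinone-methide-type closures to diequatorial furofurans, giving 17.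

Step 9. At 140 °C chloride may open the lactone at the benzylic C4, or the transient lactone enolate may expel O2 and re-add it; either process would erode the configuration at C4 or C1. The fallback sets out from 13 and comes back at 14. LiOH in aqueous THF would saponify the ester and the lactone to the hydroxy diacid F11, which stays in the flask. Acidification would relactonise it to the lactone acid F12, and gentle heating in toluene (about 90 °C) would decarboxylate F12 through its enol to 14.

Step 12. Once the phenols are free, continued exposure to hydrogen on palladium may open the furofuran by hydrogenolysis at C1–O2 or C4–O5. The fallback sets out from 17 and comes back at 18. Silane-transfer debenzylation (Pd(OAc)2 cat., Et3SiH, Et3N, CH2Cl2) is selective for aryl benzyl ethers over alkyl benzylic ethers and would give the bis(triethylsilyl) ether F13, so that no free phenol sits on the catalyst. TBAF in THF at 0 °C would then release 18.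

## Further compounds

F1 | step 6 | 5-[4-(benzyloxy)-3-methoxybenzylidene]-2,2-dimethyl-1,3-dioxane-4,6-dione | COc1cc(C=C2C(=O)OC(C)(C)OC2=O)ccc1OCc1ccccc1
F2 | step 6 | (1R,4R)-1-[4-(benzyloxy)-3-methoxyphenyl]-4-{1-[3-(benzyloxy)-4,5-dimethoxyphenyl]ethenyl}-8,8-dimethyl-2,7,9-trioxaspiro[4.5]decane-6,10-dione | COc1cc([C@H]2OC[C@H](C(=C)c3cc(OCc4ccccc4)c(OC)c(OC)c3)C23C(=O)OC(C)(C)OC3=O)ccc1OCc1ccccc1
F3 | step 6 | (2R,4R)-2-[4-(benzyloxy)-3-methoxyphenyl]-4-{1-[3-(benzyloxy)-4,5-dimethoxyphenyl]ethenyl}-3-(methoxycarbonyl)oxolane-3-carboxylic acid (mixture at C3) | COc1cc([C@H]2OC[C@H](C(=C)c3cc(OCc4ccccc4)c(OC)c(OC)c3)C2(C(=O)O)C(=O)OC)ccc1OCc1ccccc1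
F4 | step 4 | rac-1-[3-(benzyloxy)-4,5-dimethoxyphenyl]prop-2-en-1-ol | C=CC(O)c1cc(OCc2ccccc2)c(OC)c(OC)c1
F5 | step 4 | [3-(benzyloxy)-4,5-dimethoxyphenyl](oxiran-2-yl)methanol (diastereomer mixture, racemic) | OC(C1CO1)c1cc(OCc2ccccc2)c(OC)c(OC)c1
F6 | step 4 | rac-[3-(benzyloxy)-4,5-dimethoxyphenyl](oxiran-2-yl)methanone | O=C(C1CO1)c1cc(OCc2ccccc2)c(OC)c(OC)c1
F7 | step 8 | dimethyl (2R,4R)-2-[4-(benzyloxy)-3-methoxyphenyl]-4-{(R)-[3-(benzyloxy)-4,5-dimethoxyphenyl](hydroxy)methyl}oxolane-3,3-dicarboxylate | COc1cc([C@H]2OC[C@H]([C@@H](O)c3cc(OCc4ccccc4)c(OC)c(OC)c3)C2(C(=O)OC)C(=O)OC)ccc1OCc1ccccc1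
F8 | step 8 | methyl (1R,3aR,4R,6aS)-1-[4-(benzyloxy)-3-methoxyphenyl]-4-[3-(benzyloxy)-4,5-dimethoxyphenyl]-6-oxotetrahydro-1H,3H-furo[3,4-c]furan-6a(6H)-carboxylate | COc1cc([C@H]2OC[C@H]3[C@]2(C(=O)OC)C(=O)O[C@H]3c2cc(OCc4ccccc4)c(OC)c(OC)c2)ccc1OCc1ccccc1
F9 | step 8 | (1S,3aR,4R,6aS)-1-[4-(benzyloxy)-3-methoxyphenyl]-4-[3-(benzyloxy)-4,5-dimethoxyphenyl]tetrahydro-1H,3H-furo[3,4-c]furan-6-one | COc1cc([C@H]2OC[C@H]3[C@@H]2C(=O)O[C@H]3c2cc(OCc4ccccc4)c(OC)c(OC)c2)ccc1OCc1ccccc1
F10 | step 8 | (R)-[3-(benzyloxy)-4,5-dimethoxyphenyl]{(3R,4R,5S)-5-[4-(benzyloxy)-3-methoxyphenyl]-4-(hydroxymethyl)oxolan-3-yl}methanol | COc1cc([C@H]2OC[C@H]([C@@H](O)c3cc(OCc4ccccc4)c(OC)c(OC)c3)[C@@H]2CO)ccc1OCc1ccccc1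
F11 | step 9 | (2R,4R)-2-[4-(benzyloxy)-3-methoxyphenyl]-4-{(S)-[3-(benzyloxy)-4,5-dimethoxyphenyl](hydroxy)methyl}oxolane-3,3-dicarboxylic acid | COc1cc([C@H]2OC[C@H]([C@H](O)c3cc(OCc4ccccc4)c(OC)c(OC)c3)C2(C(=O)O)C(=O)O)ccc1OCc1ccccc1
F12 | step 9 | (1R,3aR,4S,6aS)-1-[4-(benzyloxy)-3-methoxyphenyl]-4-[3-(benzyloxy)-4,5-dimethoxyphenyl]-6-oxotetrahydro-1H,3H-furo[3,4-c]furan-6a(6H)-carboxylic acid | COc1cc([C@H]2OC[C@H]3[C@]2(C(=O)O)C(=O)O[C@@H]3c2cc(OCc4ccccc4)c(OC)c(OC)c2)ccc1OCc1ccccc1
F13 | step 12 | (1S,3aR,4S,6aR)-1-{3-methoxy-4-[(triethylsilyl)oxy]phenyl}-4-{3,4-dimethoxy-5-[(triethylsilyl)oxy]phenyl}tetrahydro-1H,3H-furo[3,4-c]furan | COc1cc([C@H]2OC[C@H]3[C@@H]2CO[C@@H]3c2cc(O[Si](CC)(CC)CC)c(OC)c(OC)c2)ccc1O[Si](CC)(CC)CC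
A1 | alternative 1 | (5R)-5-{[(1R,2S,5R)-5-methyl-2-(propan-2-yl)cyclohexyl]oxy}furan-2(5H)-one | O=C1O[C@@H](O[C@@H]2C[C@H](C)CC[C@H]2C(C)C)C=C1
A2 | alternative 1 | 2-[3-(benzyloxy)-4,5-dimethoxyphenyl]-1,3-dithiane | COc1cc(C2SCCCS2)cc(OCc2ccccc2)c1OC
A3 | alternative 1 | (3S,4R,5R)-3-{(S)-[4-(benzyloxy)-3-methoxyphenyl](hydroxy)methyl}-4-{2-[3-(benzyloxy)-4,5-dimethoxyphenyl]-1,3-dithian-2-yl}-5-{[(1R,2S,5R)-5-methyl-2-(propan-2-yl)cyclohexyl]oxy}oxolan-2-one | O=C1O[C@@H](O[C@@H]2C[C@H](C)CC[C@H]2C(C)C)[C@H](C2(c3cc(OCc4ccccc4)c(OC)c(OC)c3)SCCCS2)[C@H]1[C@H](O)c1ccc(OCc2ccccc2)c(OC)c1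
A4 | alternative 2 | 4-(1-{(1S,3aR,4S,6aR)-1-[4-(benzyloxy)-3-methoxyphenyl]tetrahydro-1H,3H-furo[3,4-c]furan-4-yl}ethenyl)-2,3-dimethoxycyclobut-2-en-1-one (either configuration at the ring CH) | COc1cc([C@H]2OC[C@H]3[C@@H]2CO[C@@H]3C(=C)C2C(=O)C(OC)=C2OC)ccc1OCc1ccccc1
A5 | alternative 2 | 5-{(1S,3aR,4S,6aR)-1-[4-(benzyloxy)-3-methoxyphenyl]tetrahydro-1H,3H-furo[3,4-c]furan-4-yl}-2,3-dimethoxyphenol | COc1cc([C@H]2OC[C@H]3[C@@H]2CO[C@@H]3c2cc(O)c(OC)c(OC)c2)ccc1OCc1ccccc1
A6 | alternative 3 | (1S,2E,4S)-1-[4-(benzyloxy)-3-methoxyphenyl]-4-[3-(benzyloxy)-4,5-dimethoxyphenyl]but-2-ene-1,4-diol | COc1cc([C@@H](O)/C=C/[C@H](O)c2cc(OCc3ccccc3)c(OC)c(OC)c2)ccc1OCc1ccccc1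
A7 | alternative 3 | (1S,3aS,4S,6aS)-1-[4-(benzyloxy)-3-methoxyphenyl]-4-[3-(benzyloxy)-4,5-dimethoxyphenyl]tetrahydro-1H,3H-furo[3,4-c]furan-3,6-dione | COc1cc([C@H]2OC(=O)[C@H]3[C@@H]2C(=O)O[C@@H]3c2cc(OCc4ccccc4)c(OC)c(OC)c2)ccc1OCc1ccccc1
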